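## Assumptions
- 3,5-Dihydroxy-4-methoxybenzaldehyde and 3,4,5-tris(benzyloxy)benzoic acid are purchasable.
- By analogy with cinnamaldehyde, the (R)-diarylprolinol silyl ether catalyst gives the (2R,3S)-trans-epoxy aldehyde. If the opposite sense is found, the (S)-catalyst is used.

## Retrosynthetic overview
1. Target ⇐ global hydrogenolysis of a perbenzylated galloyl ester ⇐ Mitsunobu galloylation of a 2,3-trans-flavan-3-ol. The inversion at C3 creates the 2,3-cis relationship.
2. The trans-flavan-3-ol ⇐ a one-pot acid cascade on an epoxy carbinol. An ortho-OBn group opens the epoxide 6-endo at the benzylic carbon with inversion, which forms the C ring, and the benzylic C4–OH is reduced to CH2.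
3. The epoxy carbinol ⇐ 2,4,6-tris(benzyloxy)phenyllithium + a trans-epoxy aldehyde (this forms the C4–C4a bond).
4. The epoxy aldehyde ⇐ organocatalytic iminium epoxidation of a cinnamaldehyde made from the B-ring benzaldehyde by Wittig olefination. This epoxidation is the first stereocentre-setting step. The A and B rings stay aromatic throughout, and the C ring closes in the cascade.

## Route

**Step 1**
Reactants: 1 (3,5-dihydroxy-4-methoxybenzaldehyde); 2 (benzyl bromide)
Product: 3 (3,5-bis(benzyloxy)-4-methoxybenzaldehyde)
Conditions: BnBr (2.4 equiv), K2CO3, TBAI (cat.), DMF, 60 °C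
Reagents that add atoms: benzyl bromide, BrCc1ccccc1
Why: Williamson O-benzylation of both phenols; the aldehyde and the 4-OMe group are unaffected.

**Step 2**
Reactants: 3; 4 ((triphenylphosphoranylidene)acetaldehyde)
Product: 5 ((E)-3-[3,5-bis(benzyloxy)-4-methoxyphenyl]acrylaldehyde)
Conditions: toluene, 80 °C, 16 h
Reagents that add atoms: Ph3P=CHCHO, O=CC=P(c1ccccc1)(c1ccccc1)c1ccccc1
Why: Wittig olefination with a stabilised ylide gives the E-enal (a two-carbon homologation).

**Step 3**
Reactants: 5; 6 ((R)-2-{bis[3,5-bis(trifluoromethyl)phenyl](trimethylsilyloxy)methyl}pyrrolidine, organocatalyst); 7 (hydrogen peroxide)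
Product: 8 ((2R,3S)-3-[3,5-bis(benzyloxy)-4-methoxyphenyl]oxirane-2-carbaldehyde, trans)
Conditions: 6 (10 mol%), 30% aq. H2O2 (1.3 equiv), CH2Cl2, rt, 12 h; rapid silica filtration
Reagents that add atoms: hydrogen peroxide, OO
Why: Organocatalytic iminium-activated nucleophilic epoxidation (Jørgensen–Marigo type). HOO⁻ adds to the face of the chiral iminium not shielded by the bulky aryl groups, and the resulting enamine closes the epoxide. This sets both epoxide stereocentres, trans.

**Step 4**
Reactants: 9 (phloroglucinol); 2 (benzyl bromide)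
Product: 10 (1,3,5-tris(benzyloxy)benzene)
Conditions: BnBr (3.6 equiv), K2CO3, DMF, 80 °C
Reagents that add atoms: benzyl bromide, BrCc1ccccc1
Why: Exhaustive Williamson O-benzylation gives the A-ring nucleophile precursor.

**Step 5**
Reactants: 10; 8
Product: 11 (epoxy carbinol, mixture of C4 epimers, epoxide stereochemistry as in 8)
Conditions: 10 (1.3 equiv), n-BuLi (1.25 equiv), THF, 0 °C, 1 h; cool to −78 °C, add 8, 1 h; sat. NH4Cl quench
Reagents that add atoms: none
Why: Directed ortho-lithiation between two OBn groups, then 1,2-addition of the aryllithium to the aldehyde. The C4 carbinol centre is destroyed in the next step, so its configuration is irrelevant. The epoxide stereocentres are untouched.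

**Step 6**
Reactants: 11
Product: 12 ((2R,3S)-5,7-bis(benzyloxy)-2-[3,5-bis(benzyloxy)-4-methoxyphenyl]chroman-3-ol)
Conditions: Et3SiH (4 equiv), pentamethylbenzene (3 equiv), TFA (20 equiv), CH2Cl2 (0.02 M), 0 °C → rt, 2 h; then sat. NaHCO3, then MeOH, rt, 20 min to cleave any 3-O-trifluoroacetate
Reagents that add atoms: none
Why: Proposed new method: TFA protonates the epoxide, and the 4-OMe-aryl-activated benzylic C2 is attacked 6-endo by the ortho-benzyloxy oxygen with inversion. The benzyl aryl alkyl oxonium formed is debenzylated, and pentamethylbenzene and Et3SiH trap Bn⁺. In the same pot, the tris-alkoxyaryl carbinol at C4 ionises and is reduced by Et3SiH (ionic hydrogenation), in either order. The closest known reactions are (i) acid-promoted 6-endo cycloetherification of epoxides, (ii) debenzylative cycloetherification through benzyl oxonium ions, and (iii) Et3SiH/TFA deoxygenation of electron-rich benzylic alcohols. The new element is using an aryl benzyl ether as a masked phenol nucleophile toward a benzylic epoxide, combined with C4 deoxygenation. Stereochemistry: C3 is retained from the epoxide (its CIP label stays S). Inversion at C2 from the trans-epoxide (S to R) gives the 2,3-trans (2R,3S) flavan. Dilution suppresses 4→8 dimerisation.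

**Step 7**
Reactants: 12; 13 (3,4,5-tris(benzyloxy)benzoic acid)
Product: 14 ((2R,3R)-ester: 3-O-[3,4,5-tris(benzyloxy)benzoyl] derivative of 12, 2,3-cis)
Conditions: 13 (1.5 equiv), PPh3 (1.5 equiv), DIAD (1.5 equiv), THF, 0 °C → rt, 12 h
Reagents that add atoms: 3,4,5-tris(benzyloxy)benzoic acid, OC(=O)c1cc(OCc2ccccc2)c(OCc2ccccc2)c(OCc2ccccc2)c1
Why: Mitsunobu esterification proceeds by SN2 on the alkoxyphosphonium, inverting C3 from S to R. This converts 2,3-trans into 2,3-cis and installs the galloyl ester in one step. C2 is untouched.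

**Step 8**
Reactants: 14
Product: 15 (4'-O-methylepigallocatechin-3-O-gallate, target)
Conditions: H2 (1 atm), Pd(OH)2/C, THF/MeOH 1:1, rt, 6 h
Reagents that add atoms: none (H2 adds only hydrogen)
Why: Catalytic hydrogenolysis removes all seven benzyl ethers (two on the B ring, two on the A ring, three on the galloyl group). The aryl methyl ether, the ester and both stereocentres survive these neutral conditions.

## Compound list
1 | 3,5-dihydroxy-4-methoxybenzaldehyde | COc1c(O)cc(C=O)cc1O | starting material
2 | benzyl bromide | BrCc1ccccc1 | starting material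
3 | 3,5-bis(benzyloxy)-4-methoxybenzaldehyde | COc1c(OCc2ccccc2)cc(C=O)cc1OCc1ccccc1 | intermediate
4 | (triphenylphosphoranylidene)acetaldehyde | O=CC=P(c1ccccc1)(c1ccccc1)c1ccccc1 | starting material
5 | (E)-3-[3,5-bis(benzyloxy)-4-methoxyphenyl]acrylaldehyde | COc1c(OCc2ccccc2)cc(/C=C/C=O)cc1OCc1ccccc1 | intermediate
6 | (R)-2-{bis[3,5-bis(trifluoromethyl)phenyl](trimethylsilyloxy)methyl}pyrrolidine (organocatalyst) | C[Si](C)(C)OC(c1cc(C(F)(F)F)cc(C(F)(F)F)c1)(c1cc(C(F)(F)F)cc(C(F)(F)F)c1)[C@H]1CCCN1 | starting material
7 | hydrogen peroxide | OO | starting material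
8 | (2R,3S)-trans-3-[3,5-bis(benzyloxy)-4-methoxyphenyl]oxirane-2-carbaldehyde | O=C[C@@H]1O[C@H]1c1cc(OCc2ccccc2)c(OC)c(OCc2ccccc2)c1 | intermediate
9 | phloroglucinol | Oc1cc(O)cc(O)c1 | starting material
10 | 1,3,5-tris(benzyloxy)benzene | C(c1ccccc1)Oc1cc(OCc2ccccc2)cc(OCc2ccccc2)c1 | intermediate
11 | epoxy carbinol (C4 epimers) | OC(c1c(OCc2ccccc2)cc(OCc2ccccc2)cc1OCc1ccccc1)[C@@H]1O[C@H]1c1cc(OCc2ccccc2)c(OC)c(OCc2ccccc2)c1 | intermediate
12 | (2R,3S)-tetra-O-benzyl-4'-O-methylgallocatechin | COc1c(OCc2ccccc2)cc([C@H]3Oc4cc(OCc5ccccc5)cc(OCc5ccccc5)c4C[C@@H]3O)cc1OCc1ccccc1 | intermediate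
13 | 3,4,5-tris(benzyloxy)benzoic acid | OC(=O)c1cc(OCc2ccccc2)c(OCc2ccccc2)c(OCc2ccccc2)c1 | starting material
14 | perbenzylated (2R,3R)-galloyl ester | COc1c(OCc2ccccc2)cc([C@H]3Oc4cc(OCc5ccccc5)cc(OCc5ccccc5)c4C[C@H]3OC(=O)c3cc(OCc6ccccc6)c(OCc6ccccc6)c(OCc6ccccc6)c3)cc1OCc1ccccc1 | intermediate
15 | 4'-O-methylepigallocatechin-3-O-gallate | COc1c(O)cc([C@H]2Oc3cc(O)cc(O)c3C[C@H]2OC(=O)c2cc(O)c(O)c(O)c2)cc1O | target

## Summary
- Total steps: 8 (step 4 is a parallel preparation of the A-ring arene).
- Longest linear sequence: 7 (steps 1, 2, 3, 5, 6, 7, 8).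

**Three steps most likely to fail**
1. **Step 6 (the proposed new cascade).** Competing side reactions are epoxide opening by trifluoroacetate, hydride delivery to the benzylic epoxide carbon, C-benzylation of the A ring, loss of other O-benzyl groups in TFA, 4→8 dimerisation, and cis-epimer formation through SN1 character.
   - Fallback: a stepwise route with a different A-ring oxygen protection. Prepare 2-lithio-1-(MOM-oxy)-3,5-bis(benzyloxy)benzene for step 5 and add it to 8. Oxidise the carbinol (Dess–Martin) to the α,β-epoxy ketone. TsOH/MeOH then removes the MOM group and closes the ring 6-endo (Algar–Flynn–Oyamada-type), giving the 2,3-trans-3-hydroxyflavanone. NaBH4 and then Et3SiH/TFA remove the C4 oxygen to reach 12.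
2. **Step 7 (Mitsunobu inversion).** B-ring (p-methoxyaryl) neighbouring-group participation could give retention (trans ester), or elimination to the flav-3-ene could compete.
   - Fallback: Dess–Martin oxidation of 12 to the flavan-3-one, L-selectride reduction to the 2,3-cis alcohol, then EDC/DMAP esterification with 13.
3. **Step 5 (aryllithium addition to the epoxy aldehyde).** The lithiation of 10 (benzylic lithiation or Wittig rearrangement could compete) and the survival of the sensitive epoxy aldehyde are both uncertain.
   - Fallback: build C4–C4a before the epoxidation. Claisen–Schmidt condensation of 2'-(MOM-oxy)-4',6'-bis(benzyloxy)acetophenone with 3 gives the chalcone. Metal-free phase-transfer (cinchona ammonium) epoxidation with H2O2/NaOH then gives the chiral α,β-epoxy ketone. This enters the TsOH/MeOH ring closure and the NaBH4 then Et3SiH/TFA sequence described in item 1.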